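**Retrosynthetic overview**

1. Both benzene rings are bought: aldehyde 1 is turned into the (E)-propenylphenol 2, and the guaiacol ring comes from eugenol 3. Only the dihydrofuran ring has to be made.
2. Key disconnection: C3–C3a and C2–O1 are cut together. This is an oxidative 8–5′ [3+2] coupling of 2 with 3 on a chiral iron phosphate, through phenoxyl radical 4 and benzylic cation 5 (the O-methyl counterpart of the biosynthetic quinone methide), giving trans-dihydrobenzofuran 6 with both stereocentres.
3. Last disconnection: the (E)-propenyl group of target 7 comes from the allyl group of 6 by double-bond migration. Eugenol is used because a free propenylphenol would dimerise under the oxidant.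
4. Ring order: the two benzene rings are present from the start; the dihydrofuran ring is the only ring formed (step 2).

Assumption: the sense of induction of the new asymmetric step cannot be predicted with certainty; the enantiomer of the phosphate that gives the (2S,3S) series is used.

**Route**

Step 1
Reactants: 1 3-hydroxy-4,5-dimethoxybenzaldehyde
Product: 2 (E)-2,3-dimethoxy-5-(prop-1-en-1-yl)phenol
Conditions: CrCl2 (8 equiv), CH3CHI2 (2 equiv), THF, 25 °C; minor (Z)-isomer removed on AgNO3-doped silica
Reagents that add atoms: 1,1-diiodoethane, CC(I)I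
Why: Takai–Utimoto olefination, in which the geminal dichromium reagent formed from 1,1-diiodoethane and CrCl2 adds to the aldehyde and the adduct eliminates with aryl and methyl anti to give the (E)-alkene (typically ≥ 9:1); the weakly basic organochromium reagent tolerates the free phenol, and no stereocentre is formed.

Step 2
Reactants: 2 (E)-2,3-dimethoxy-5-(prop-1-en-1-yl)phenol; 3 eugenol (4-allyl-2-methoxyphenol, 3 equiv)
Product: 6 (2S,3S)-5-allyl-2-(3-hydroxy-4,5-dimethoxyphenyl)-7-methoxy-3-methyl-2,3-dihydro-1-benzofuran, via eugenoxyl radical 4 (not isolated), via benzylic cation 5 (not isolated)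
Conditions: FeL3 (5 mol%; L = 3,3′-bis(2,4,6-triisopropylphenyl)-1,1′-binaphthyl-2,2′-diyl phosphate, enantiomer as required for 6; made beforehand from Fe(ClO4)3 and the acid HL), t-BuOOt-Bu (1.5 equiv), ClCH2CH2Cl/(CF3)2CHOH 1:1, 0 °C → rt, slow addition of 2
Reagents that add atoms: none
Why: Proposed new method: trivalent iron takes up eugenol 3 as a chelating guaiacolate and the peroxide oxidises it to the iron-bound eugenoxyl radical 4, whose only free ortho carbon is electrophilic; the propenyl β-carbon of 2 (the most nucleophilic π-bond present, docked through its own phenol on the same metal centre or on a phosphate oxygen inside the pocket of the three phosphates) adds to that carbon on one enantioface, which sets C3 as S; the ring re-aromatises and a second one-electron oxidation gives the para-methoxy-stabilised benzylic cation 5, which the phenol oxygen closes anti to the methyl group so that C2 is S and the ring is trans; the reaction type is an oxidative phenol–alkene [3+2] coupling, and the closest known reactions are the racemic FeCl3-catalysed oxidative [3+2] coupling of phenols with β-methylstyrenes to trans-2-aryl-3-methyl-2,3-dihydrobenzofurans, the ortho-selective iron/peroxide coupling of 2-methoxy-4-alkylphenols with π-nucleophiles in (CF3)2CHOH, and the enantioselective oxidative coupling of 2-naphthols with chiral iron tris(binaphthyl phosphate) catalysts.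

Step 3
Reactants: 6 (2S,3S)-5-allyl-2-(3-hydroxy-4,5-dimethoxyphenyl)-7-methoxy-3-methyl-2,3-dihydro-1-benzofuran
Product: 7 (2S,3S)-2-(3-hydroxy-4,5-dimethoxyphenyl)-7-methoxy-3-methyl-5-[(E)-prop-1-en-1-yl]-2,3-dihydro-1-benzofuran (CNP0299956.1)
Conditions: [(C5H5)Ru(NCMe)(iPr2P–Im)]PF6 (2 mol%; Im = 4-tert-butyl-1-methylimidazol-2-yl), acetone, 40 °C
Reagents that add atoms: none
Why: Alkene isomerisation, in which the bifunctional ruthenium catalyst moves the terminal double bond one position by allylic proton transfer at the metal (the imidazole nitrogen is the internal base) and stops at the styrene, giving the (E)-isomer with > 99:1 selectivity as it does for eugenol itself; the free phenol is tolerated and neither stereocentre is touched.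

**Compound list**

1 | 3-hydroxy-4,5-dimethoxybenzaldehyde | O=Cc1cc(O)c(OC)c(OC)c1 | starting material
2 | (E)-2,3-dimethoxy-5-(prop-1-en-1-yl)phenol | C/C=C/c1cc(O)c(OC)c(OC)c1 | intermediate
3 | eugenol (4-allyl-2-methoxyphenol) | C=CCc1ccc(O)c(OC)c1 | starting material
4 | eugenoxyl radical (4-allyl-2-methoxyphenoxyl, held on iron) | C=CCc1ccc([O])c(OC)c1 | intermediate
5 | benzylic cation, (2R)-2-(5-allyl-2-hydroxy-3-methoxyphenyl)-1-(3-hydroxy-4,5-dimethoxyphenyl)propan-1-ylium | C=CCc1cc(OC)c(O)c(c1)[C@H](C)[CH+]c1cc(O)c(OC)c(OC)c1 | intermediate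
6 | (2S,3S)-5-allyl-2-(3-hydroxy-4,5-dimethoxyphenyl)-7-methoxy-3-methyl-2,3-dihydro-1-benzofuran | C=CCc1cc(OC)c2c(c1)[C@H](C)[C@@H](c1cc(O)c(OC)c(OC)c1)O2 | intermediate
7 | (2S,3S)-2-(3-hydroxy-4,5-dimethoxyphenyl)-7-methoxy-3-methyl-5-[(E)-prop-1-en-1-yl]-2,3-dihydro-1-benzofuran | C/C=C/c1cc(OC)c2c(c1)[C@H](C)[C@@H](c1cc(O)c(OC)c(OC)c1)O2 | target

**Totals**

Total step count: 3. Longest linear sequence: 3 steps (1 → 2 → 6 → 7; eugenol 3 enters in step 2).

**Steps most likely to fail, with fallbacks**

Step 2 is the most likely to fail. Three things are untested: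
- enantio-induction by the chiral iron phosphate in a phenol–alkene coupling;
- selectivity for oxidising eugenol when 2 carries a phenol of its own;
- the stability of 2 in the acidic fluorinated medium, where it may dimerise.

The fallback gives up catalyst control and resolves instead. It sets out from 2 (3 is used as in the route) and comes back at 6.
- Acetylation of 2 (Ac2O, pyridine, rt) gives (E)-2,3-dimethoxy-5-(prop-1-en-1-yl)phenyl acetate F1, so that eugenol is the only phenol in the flask.
- F1 and 3 (3 equiv) are coupled with the achiral parent system (FeCl3 10 mol%, t-BuOOt-Bu, ClCH2CH2Cl/(CF3)2CHOH 4:1, rt) to racemic trans-5-(5-allyl-7-methoxy-3-methyl-2,3-dihydro-1-benzofuran-2-yl)-2,3-dimethoxyphenyl acetate F2.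
- K2CO3 in MeOH removes the acetate to give racemic trans-5-(5-allyl-7-methoxy-3-methyl-2,3-dihydro-1-benzofuran-2-yl)-2,3-dimethoxyphenol F3.
- Preparative SFC on an amylose tris(3,5-dimethylphenylcarbamate) phase separates the enantiomers; the (2S,3S) enantiomer is 6.

Step 1 is next. The phenol may consume part of the chromium reagent, and the E:Z ratio for aromatic aldehydes may stay near 9:1, which would erode the enantioselectivity of step 2. The fallback replaces the chromium olefination by addition and elimination; it sets out from 1 and comes back at 2.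
- EtMgBr (2.5 equiv, THF, 0 °C → rt) adds to the aldehyde to give racemic 1-(3-hydroxy-4,5-dimethoxyphenyl)propan-1-ol F4.
- Acid-catalysed dehydration (p-TsOH·H2O 2 mol%, toluene, 80 °C) gives 2 as the thermodynamic (E)-alkene.

Step 3 is the least risky. The catalyst could be inhibited by the phenol, or could leave an inseparable trace of (Z)-alkene or unreacted allyl compound. The fallback moves the double bond by hydration and elimination instead of catalytic migration; it sets out from 6 and comes back at 7.
- Mukaiyama hydration (Co(acac)2 20 mol%, PhSiH3, O2, THF/i-PrOH, rt) gives the Markovnikov alcohol 1-[(2S,3S)-2-(3-hydroxy-4,5-dimethoxyphenyl)-7-methoxy-3-methyl-2,3-dihydro-1-benzofuran-5-yl]propan-2-ol F5.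
- Appel iodination (PPh3, I2, imidazole, CH2Cl2, 0 °C; phenols are inert to it) gives (2S,3S)-2-(3-hydroxy-4,5-dimethoxyphenyl)-5-(2-iodopropyl)-7-methoxy-3-methyl-2,3-dihydro-1-benzofuran F6.
- E2 elimination with DBU (toluene, 80 °C) goes through the acidic benzylic hydrogen into conjugation and gives the (E)-propenyl compound 7; any allyl isomer formed is 6 and can be recycled.

**Further compounds**

F1 | step 2 | (E)-2,3-dimethoxy-5-(prop-1-en-1-yl)phenyl acetate | C/C=C/c1cc(OC(C)=O)c(OC)c(OC)c1
F2 | step 2 | racemic trans-5-(5-allyl-7-methoxy-3-methyl-2,3-dihydro-1-benzofuran-2-yl)-2,3-dimethoxyphenyl acetate, (2S,3S) plus (2R,3R) | C=CCc1cc(OC)c2c(c1)[C@H](C)[C@@H](c1cc(OC(C)=O)c(OC)c(OC)c1)O2.C=CCc1cc(OC)c2c(c1)[C@@H](C)[C@H](c1cc(OC(C)=O)c(OC)c(OC)c1)O2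
F3 | step 2 | racemic trans-5-(5-allyl-7-methoxy-3-methyl-2,3-dihydro-1-benzofuran-2-yl)-2,3-dimethoxyphenol, (2S,3S) plus (2R,3R) | C=CCc1cc(OC)c2c(c1)[C@H](C)[C@@H](c1cc(O)c(OC)c(OC)c1)O2.C=CCc1cc(OC)c2c(c1)[C@@H](C)[C@H](c1cc(O)c(OC)c(OC)c1)O2
F4 | step 1 | racemic 1-(3-hydroxy-4,5-dimethoxyphenyl)propan-1-ol | CCC(O)c1cc(O)c(OC)c(OC)c1
F5 | step 3 | 1-[(2S,3S)-2-(3-hydroxy-4,5-dimethoxyphenyl)-7-methoxy-3-methyl-2,3-dihydro-1-benzofuran-5-yl]propan-2-ol, both carbinol epimers | CC(O)Cc1cc(OC)c2c(c1)[C@H](C)[C@@H](c1cc(O)c(OC)c(OC)c1)O2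
F6 | step 3 | (2S,3S)-2-(3-hydroxy-4,5-dimethoxyphenyl)-5-(2-iodopropyl)-7-methoxy-3-methyl-2,3-dihydro-1-benzofuran, both epimers at the iodide carbon | CC(I)Cc1cc(OC)c2c(c1)[C@H](C)[C@@H](c1cc(O)c(OC)c(OC)c1)O2
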